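**Retrosynthetic overview**
- The hexyl chain is a 2-deoxy-L-fucose skeleton, so C3, C4 and C5 are taken unchanged from L-fucose; the last step opens a 1-C-aryl 2-deoxy-L-fucopyranose hemiketal by catalyst-controlled ketone reduction, which sets C1.
- The myristate is placed on the equatorial 3-OH of that cyclic hemiketal, where O5 is the ring oxygen and O1 is a tertiary hemiketal OH.
- Key C–C bond: sugar C1 to the future oxazole C4, made by a C1-lithiated L-fucal (acyl-anion equivalent of the anomeric carbonyl) attacking chloroacetyl Weinreb amide.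
- The central oxazole is then closed by a Hantzsch condensation of the resulting α-halo ketone with 2-(oxazol-5-yl)acetamide.
- Ring order: the pyran comes with L-fucose and is opened last; the terminal oxazole is formed first (cycloisomerisation of a propargyl formamide ynoate); the central oxazole second.

Assumption: hemiketals 22 and 24 and tetraacetate 2 are equilibrating anomeric mixtures and are drawn without configuration at C1; sugar numbering (C1–C6) is used for the chain throughout.

**Step 1**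
Reactants: 1 L-fucose
Product: 4 3,4-di-O-acetyl-L-fucal, via fucose tetraacetate 2 (not isolated), via acetobromofucose 3 (not isolated)
Conditions: Ac2O, cat. HBr/AcOH, rt; then 33% HBr/AcOH, rt; then Zn, CuSO4·5H2O, NaOAc, AcOH–H2O, 0 °C→rt (one pot)
Reagents that add atoms: acetic anhydride CC(=O)OC(C)=O
Why: One-pot peracetylation, anomeric bromination and zinc reductive elimination (Fischer–Zach glycal synthesis) removes C1/C2 oxygens and leaves C3, C4 and C5 of L-fucose untouched.

**Step 2**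
Reactants: 4 3,4-di-O-acetyl-L-fucal
Product: 6 3,4-bis-O-(tert-butyldimethylsilyl)-L-fucal, via L-fucal 5 (not isolated)
Conditions: K2CO3 (cat.), MeOH, rt; evaporate; TBSOTf, 2,6-lutidine, CH2Cl2, 0 °C→rt
Reagents that add atoms: tert-butyldimethylsilyl triflate CC(C)(C)[Si](C)(C)OS(=O)(=O)C(F)(F)F
Why: Zemplén-type transesterification followed by silylation exchanges the base-labile acetates for silyl ethers that survive t-BuLi; no stereocentre is touched.

**Step 3** (key step)
Reactants: 6 3,4-bis-O-TBS-L-fucal; 7 2-chloro-N-methoxy-N-methylacetamide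
Product: 10 1-C-(chloroacetyl)-3,4-bis-O-TBS-L-fucal, via 1-lithio glycal 8 (not isolated), via lithium hemiaminal chelate 9 (not isolated)
Conditions: t-BuLi (3.5 equiv), THF, −78→0 °C; recool, 7, −78→−40 °C; AcOH quench
Reagents that add atoms: none
Why: Vinylic C1 lithiation gives an α-alkoxyvinyl anion, an acyl-anion equivalent of the normally electrophilic anomeric carbonyl, which adds to the Weinreb carbonyl (also electrophilic) and after chelate collapse gives the masked 1,2-dicarbonyl (Weinreb ketone synthesis); no new stereocentre is formed.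

**Step 4**
Reactants: 11 propargylamine; 12 ethyl formate
Product: 13 N-(prop-2-yn-1-yl)formamide
Conditions: HCO2Et (neat, excess), reflux
Reagents that add atoms: none
Why: Aminolysis of the formate ester (N-formylation) installs the carbon that becomes C2 of the terminal oxazole.

**Step 5**
Reactants: 13 N-(prop-2-yn-1-yl)formamide; 14 methyl chloroformate
Product: 16 methyl 4-formamidobut-2-ynoate, via dilithio dianion 15 (not isolated)
Conditions: n-BuLi (2.1 equiv), THF, −78 °C; ClCO2Me (1.0 equiv), −78 °C; AcOH quench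
Reagents that add atoms: none
Why: In the N,C-dianion the more basic acetylide carbon reacts first with one equivalent of chloroformate (acetylide C-acylation), as known for N-Boc-propargylamine.

**Step 6**
Reactants: 16 methyl 4-formamidobut-2-ynoate
Product: 19 2-(1,3-oxazol-5-yl)acetamide, via alkylidene oxazoline 17 (not isolated), via methyl oxazol-5-ylacetate 18 (not isolated)
Conditions: Cs2CO3 (0.1 equiv), MeCN, 40 °C; filter, evaporate; 7 M NH3/MeOH, rt
Reagents that add atoms: ammonia N
Why: Base-mediated 5-exo-dig oxa-Michael cycloisomerisation of the propargylic formamide onto the ynoate, aromatising 1,3-H shift to the 5-substituted oxazole, then ester ammonolysis.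

**Step 7**
Reactants: 10 1-C-(chloroacetyl)-3,4-bis-O-TBS-L-fucal; 19 2-(1,3-oxazol-5-yl)acetamide
Product: 21 1-C-[2-(1,3-oxazol-5-ylmethyl)-1,3-oxazol-4-yl]-3,4-bis-O-TBS-L-fucal, via iodoketone 20 (not isolated)
Conditions: NaI, acetone, rt; filter, evaporate; 19, AgSbF6, 2,6-di-tert-butyl-4-methylpyridine, 4 Å MS, (CH2Cl)2, 55 °C, dark
Reagents that add atoms: none
Why: Finkelstein exchange then silver-mediated Hantzsch (Blümlein–Lewy) oxazole synthesis: amide O is alkylated at CH2, amide N condenses with the ketone, so the ketone carbon becomes oxazole C4 and the sugar sits at C4; the hindered base buffers the acid so the enol ether survives.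

**Step 8**
Reactants: 21 1-C-(bis-oxazolyl)-3,4-bis-O-TBS-L-fucal
Product: 22 1-C-[2-(1,3-oxazol-5-ylmethyl)-1,3-oxazol-4-yl]-2,6-dideoxy-L-lyxo-hexopyranose
Conditions: 2 M aq. HCl–THF (1:3), rt
Reagents that add atoms: water O
Why: Acid-catalysed hydration of the aryl-substituted enol ether (C2 protonation, water capture of the aryl-stabilised oxocarbenium) unveils the C1 ketone as its hemiketal while both TBS ethers are hydrolysed.

**Step 9**
Reactants: 22 hemiketal triol; 23 tetradecanoyl chloride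
Product: 24 3-O-tetradecanoyl derivative of 22
Conditions: Me2SnCl2 (5 mol %), i-Pr2NEt, THF, 0 °C→rt
Reagents that add atoms: none
Why: Tin-catalysed regioselective acylation of a cis-1,2-diol goes to the equatorial 3-OH over the axial 4-OH (as for fucosides), while the tertiary hemiketal OH and ring-bound O5 do not compete.

**Step 10**
Reactants: 24 3-O-tetradecanoyl hemiketal
Product: 26 (1R,3S,4R,5S)-1,4,5-trihydroxy-1-[2-(1,3-oxazol-5-ylmethyl)-1,3-oxazol-4-yl]hexan-3-yl tetradecanoate, via open-chain ketone 25 (not isolated)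
Conditions: RuCl[(R,R)-TsDPEN](p-cymene) (3 mol %), HCO2H–Et3N (5:2), CH2Cl2, 30 °C
Reagents that add atoms: none
Why: Noyori asymmetric transfer hydrogenation of the ring-chain-equilibrated heteroaryl ketone, in which the (R,R)-catalyst gives the (R)-carbinol (same sense as (R)-1-phenylethanol, oxazolyl as the aryl group), i.e. C1 syn to C3, under mildly acidic conditions that disfavour β-elimination and acyl migration.

**Compound list**
1 | L-fucose (6-deoxy-L-galactopyranose) | C[C@@H]1OC(O)[C@@H](O)[C@H](O)[C@@H]1O | starting material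
2 | 1,2,3,4-tetra-O-acetyl-L-fucopyranose | C[C@@H]1OC(OC(C)=O)[C@@H](OC(C)=O)[C@H](OC(C)=O)[C@@H]1OC(C)=O | intermediate
3 | 2,3,4-tri-O-acetyl-α-L-fucopyranosyl bromide | C[C@@H]1O[C@@H](Br)[C@@H](OC(C)=O)[C@H](OC(C)=O)[C@@H]1OC(C)=O | intermediate
4 | 3,4-di-O-acetyl-L-fucal (1,5-anhydro-2,6-dideoxy-L-lyxo-hex-1-enitol diacetate) | C[C@@H]1OC=C[C@H](OC(C)=O)[C@@H]1OC(C)=O | intermediate
5 | L-fucal | C[C@@H]1OC=C[C@H](O)[C@@H]1O | intermediate
6 | 3,4-bis-O-(tert-butyldimethylsilyl)-L-fucal | C[C@@H]1OC=C[C@H](O[Si](C)(C)C(C)(C)C)[C@@H]1O[Si](C)(C)C(C)(C)C | intermediate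
7 | 2-chloro-N-methoxy-N-methylacetamide | CON(C)C(=O)CCl | starting material
8 | 1-lithio-3,4-bis-O-TBS-L-fucal | C[C@@H]1OC([Li])=C[C@H](O[Si](C)(C)C(C)(C)C)[C@@H]1O[Si](C)(C)C(C)(C)C | intermediate
9 | lithium alkoxide of the tetrahedral adduct of 8 with 7 (N-methoxy-N-methyl hemiaminal) | C[C@@H]1OC(C(CCl)(O[Li])N(C)OC)=C[C@H](O[Si](C)(C)C(C)(C)C)[C@@H]1O[Si](C)(C)C(C)(C)C | intermediate
10 | 2-chloro-1-(3,4-bis-O-TBS-L-fucal-1-yl)ethan-1-one | C[C@@H]1OC(C(=O)CCl)=C[C@H](O[Si](C)(C)C(C)(C)C)[C@@H]1O[Si](C)(C)C(C)(C)C | intermediate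
11 | propargylamine | C#CCN | starting material
12 | ethyl formate | CCOC=O | starting material
13 | N-(prop-2-yn-1-yl)formamide | C#CCNC=O | intermediate
14 | methyl chloroformate | COC(=O)Cl | starting material
15 | N,C-dilithio derivative of 13 | [Li]C#CCN([Li])C=O | intermediate
16 | methyl 4-formamidobut-2-ynoate | COC(=O)C#CCNC=O | intermediate
17 | methyl 2-(1,3-oxazol-5(4H)-ylidene)acetate (alkene geometry not defined) | COC(=O)C=C1CN=CO1 | intermediate
18 | methyl 2-(1,3-oxazol-5-yl)acetate | COC(=O)Cc1cnco1 | intermediate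
19 | 2-(1,3-oxazol-5-yl)acetamide | NC(=O)Cc1cnco1 | intermediate
20 | 2-iodo-1-(3,4-bis-O-TBS-L-fucal-1-yl)ethan-1-one | C[C@@H]1OC(C(=O)CI)=C[C@H](O[Si](C)(C)C(C)(C)C)[C@@H]1O[Si](C)(C)C(C)(C)C | intermediate
21 | 4-(3,4-bis-O-TBS-L-fucal-1-yl)-2-(1,3-oxazol-5-ylmethyl)-1,3-oxazole | C[C@@H]1OC(c2coc(Cc3cnco3)n2)=C[C@H](O[Si](C)(C)C(C)(C)C)[C@@H]1O[Si](C)(C)C(C)(C)C | intermediate
22 | 1-C-[2-(1,3-oxazol-5-ylmethyl)-1,3-oxazol-4-yl]-2,6-dideoxy-L-lyxo-hexopyranose (hemiketal) | C[C@@H]1OC(O)(c2coc(Cc3cnco3)n2)C[C@H](O)[C@@H]1O | intermediate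
23 | tetradecanoyl (myristoyl) chloride | CCCCCCCCCCCCCC(Cl)=O | starting material
24 | 3-O-tetradecanoyl-1-C-[2-(1,3-oxazol-5-ylmethyl)-1,3-oxazol-4-yl]-2,6-dideoxy-L-lyxo-hexopyranose | C[C@@H]1OC(O)(c2coc(Cc3cnco3)n2)C[C@H](OC(=O)CCCCCCCCCCCCC)[C@@H]1O | intermediate
25 | (3S,4R,5S)-4,5-dihydroxy-1-[2-(1,3-oxazol-5-ylmethyl)-1,3-oxazol-4-yl]-1-oxohexan-3-yl tetradecanoate | CCCCCCCCCCCCCC(=O)O[C@@H](CC(=O)c1coc(Cc2cnco2)n1)[C@H](O)[C@H](C)O | intermediate
26 | (1R,3S,4R,5S)-1,4,5-trihydroxy-1-[2-(1,3-oxazol-5-ylmethyl)-1,3-oxazol-4-yl]hexan-3-yl tetradecanoate | CCCCCCCCCCCCCC(=O)O[C@@H](C[C@@H](O)c1coc(Cc2cnco2)n1)[C@H](O)[C@H](C)O | target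

**Counts**
Total steps: 10. Longest linear sequence: 7 (steps 1, 2, 3, 7, 8, 9, 10 from L-fucose); the amide branch is 3 steps (4, 5, 6).

**Three steps most likely to fail**

Step 7 (Hantzsch closure on an acid-sensitive glycal ketone; weak amide nucleophile, possible N-alkylation of the oxazole, enol-ether damage). The fallback makes the same C1–C4 bond by cross-coupling instead of ring synthesis; it sets out from 6 and 19 and returns at 21. Compound 6 is lithiated as in step 3 and quenched with Bu3SnCl to give 1-(tributylstannyl)-3,4-bis-O-TBS-L-fucal F1. Amide 19 is heated with chloroacetyl chloride to give N-(chloroacetyl)-2-(1,3-oxazol-5-yl)acetamide F2, which is cyclised with NaH in DME to 2-(1,3-oxazol-5-ylmethyl)-1,3-oxazol-4(5H)-one F3 and triflated (Tf2O, Et3N, −78 °C) to 2-(1,3-oxazol-5-ylmethyl)-1,3-oxazol-4-yl triflate F4. Stille coupling of F1 with F4 (Pd(PPh3)4, CuI, LiCl, dioxane, 90 °C) gives 21.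

Step 8 (protic hydration may be accompanied by Ferrier-type loss of the C3 oxygen or dehydration of the β-hydroxy ketone). The fallback replaces protic hydration by halohydrin formation and radical dehalogenation; it sets out from 21 and returns at 22. TBAF in THF gives the diol 1-C-[2-(1,3-oxazol-5-ylmethyl)-1,3-oxazol-4-yl]-L-fucal F5. NIS in MeCN–H2O at 0 °C gives the 2-deoxy-2-iodo hemiketal F6. Bu3SnH/AIBN in toluene at 80 °C removes the iodine to give 22.

Step 10 (the hemiketal may open too slowly, or the β-acyloxy ketone may eliminate or the ester migrate under the amine/formate medium, or the diastereoselectivity may be low). The fallback locks the open chain first and uses an anhydrous borane reduction; it sets out from 24 and returns at 26. 2-Methoxypropene/PPTS in CH2Cl2 traps the open-chain form as the 4,5-O-isopropylidene ketone F7. (S)-Me-CBS with catecholborane in toluene at −40 °C gives the (1R)-alcohol 4,5-O-isopropylidene derivative F8. 80% aq. AcOH at rt removes the acetonide to give 26.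

**Further compounds**
F1 | step 7 | 1-(tributylstannyl)-3,4-bis-O-TBS-L-fucal | C[C@@H]1OC([Sn](CCCC)(CCCC)CCCC)=C[C@H](O[Si](C)(C)C(C)(C)C)[C@@H]1O[Si](C)(C)C(C)(C)C
F2 | step 7 | N-(chloroacetyl)-2-(1,3-oxazol-5-yl)acetamide | ClCC(=O)NC(=O)Cc1cnco1
F3 | step 7 | 2-(1,3-oxazol-5-ylmethyl)-1,3-oxazol-4(5H)-one | O=C1COC(Cc2cnco2)=N1
F4 | step 7 | 2-(1,3-oxazol-5-ylmethyl)-1,3-oxazol-4-yl trifluoromethanesulfonate | FC(F)(F)S(=O)(=O)Oc1coc(Cc2cnco2)n1
F5 | step 8 | 1-C-[2-(1,3-oxazol-5-ylmethyl)-1,3-oxazol-4-yl]-L-fucal (3,4-diol) | C[C@@H]1OC(c2coc(Cc3cnco3)n2)=C[C@H](O)[C@@H]1O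
F6 | step 8 | 2-iodo derivative of 22 (2,6-dideoxy-2-iodo hemiketal, C1/C2 configuration not defined) | C[C@@H]1OC(O)(c2coc(Cc3cnco3)n2)C(I)[C@H](O)[C@@H]1O
F7 | step 10 | 4,5-O-isopropylidene derivative of ketone 25 | CCCCCCCCCCCCCC(=O)O[C@@H](CC(=O)c1coc(Cc2cnco2)n1)[C@@H]1OC(C)(C)O[C@H]1C
F8 | step 10 | 4,5-O-isopropylidene derivative of 26 | CCCCCCCCCCCCCC(=O)O[C@@H](C[C@@H](O)c1coc(Cc2cnco2)n1)[C@@H]1OC(C)(C)O[C@H]1C
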